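The synthesis rests on cutting the C6–C7 bond of the cyclohexanone ring. In that ring the C7 tertiary carbinol and the C10 ketone are 1,4-related, a pattern of mismatched polarity that lies hidden in 2-methylfuran: oxidative opening gives a Z ene-dione with C7 to C10 in place. One operation, an (R)-proline-catalysed enamine aldol of the C5 aldehyde onto the C7 ketone, closes the six-membered ring, forms C6–C7 and sets both ring stereocentres. Its precursor is the acyclic keto aldehyde (5Z)-3,3-dimethyl-4,7-dioxooct-5-enal. The C1–C4 chain, with C3 taken from (S)-citramalic acid, is then joined at C4=C5 by Julia–Kocienski olefination, and umbelliferone is attached last.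

Key step: step 3

Remark on numbering: the chain is numbered from the ether end, O–C1H2–C2H2–C3(Me)(OH)–C4H2–C5H2–C6H–C7(Me)(OH)–C8H2–C9H2–C10(=O)–C11Me2, with C6 to C11 forming the ring; these labels are used for all intermediates.

Assumption: the ring-closing aldol passes through the hydrogen-bonded enamine transition state accepted for proline aldols; on that basis (R)-proline is the enantiomer expected to give 6R,7S.

Remark on the precursor: compound 4 is made with a neutral oxidant (dimethyldioxirane as its usual acetone solution) and used without chromatography, because its E isomer cannot cyclise.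

Step 1
Reactants: 1 2-methylfuran; 2 3-methylbut-2-enal
Product: 3 3-methyl-3-(5-methylfuran-2-yl)butanal
Conditions: p-TsOH·H2O (5 mol %), 2 (3 equiv), CH2Cl2, −20 → 0 °C
Reagents that add atoms: none
Why: Acid-catalysed Friedel–Crafts conjugate addition, in which C5 of the furan attacks the protonated enal at its tertiary β-carbon (the mode known for 2-methylfuran with mesityl oxide and simpler enals), while excess enal and low temperature limit attack at the aldehyde carbon; no stereocentre is formed.

Step 2
Reactants: 3 3-methyl-3-(5-methylfuran-2-yl)butanal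
Product: 4 (5Z)-3,3-dimethyl-4,7-dioxooct-5-enal
Conditions: dimethyldioxirane (1.05 equiv, about 0.07 M in acetone), −20 → 0 °C, dark; concentrate below 0 °C, use crude
Reagents that add atoms: dimethyldioxirane, CC1(C)OO1
Why: Oxidative ring opening of a 2,5-dialkylfuran by a dioxirane (epoxidation of the furan, then opening) is known to give the Z ene-dione only, and the neutral reagent leaves the aldehyde untouched and gives only acetone, so 4 can be carried on before it isomerises.

Step 3
Reactants: 4 (5Z)-3,3-dimethyl-4,7-dioxooct-5-enal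
Product: 5 (1R,6S)-6-hydroxy-2,2,6-trimethyl-3-oxocyclohex-4-ene-1-carbaldehyde (hydroxyl cis to formyl)
Conditions: (R)-proline (20 mol %), CH2Cl2 (0.05 M), 0 °C → rt, dark; filter, use crude at once
Reagents that add atoms: none
Why: Proposed new method: (R)-proline condenses with the unhindered C5 aldehyde to an E enamine whose C6 adds to the C7 ketone, which the Z C8=C9 bond holds within reach and the carboxylic acid activates by a hydrogen bond, and hydrolysis of the iminium ion releases 5 and the catalyst. The closest known reaction is the proline-catalysed 6-enolexo aldolisation of saturated keto aldehydes and dialdehydes; a ketone that is part of a Z ene-dione has not been shown as the acceptor. The single ring closes in the 6-(enolexo)-exo-trig mode. C6 is set by the catalyst, (R)-proline directing the ketone to the enamine face that gives 6R (the mirror image of the sense that (S)-proline shows in aldehyde aldols), and C7 follows from the transition state: the C7 methyl lies pseudo-equatorial to avoid the axial C11 methyl, so the ketone oxygen is pseudo-axial and gauche to the enamine carbon across which it is hydrogen-bonded, which places hydroxyl and formyl cis. The step needs aldol at C7 to beat conjugate addition at C8 (5-endo-trig, disfavoured), amine addition to the ene-dione with Z to E isomerisation, and the base-type aldol of the C7 methyl onto C10 that turns Z ene-diones into 4-hydroxycyclopentenones; the aldehyde forms its enamine far faster than either ketone, C10 is shielded by the C11 gem-dimethyl group, and weakly acidic, dilute, cold and dark conditions avoid enolate chemistry and isomerisation.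

Step 4
Reactants: 5 (1R,6S)-6-hydroxy-2,2,6-trimethyl-3-oxocyclohex-4-ene-1-carbaldehyde
Product: 6 (4S,5S)-4-hydroxy-5-(hydroxymethyl)-4,6,6-trimethylcyclohex-2-en-1-one
Conditions: NaBH(OAc)3 (1.5 equiv), AcOH, MeCN, −20 → 0 °C
Reagents that add atoms: none
Why: Chemoselective hydride reduction, in which NaBH(OAc)3 reduces the aldehyde (helped by delivery from the neighbouring C7 hydroxyl) but not the hindered conjugated C10 ketone, and the mildly acidic medium prevents retro-aldol cleavage and C6 epimerisation, so both stereocentres are kept.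

Step 5
Reactants: 6 (4S,5S)-4-hydroxy-5-(hydroxymethyl)-4,6,6-trimethylcyclohex-2-en-1-one
Product: 7 (4S,5R)-4-hydroxy-4,6,6-trimethyl-5-{[(1-phenyl-1H-tetrazol-5-yl)sulfanyl]methyl}cyclohex-2-en-1-one
Conditions: 1-phenyl-1H-tetrazole-5-thiol, PPh3, DIAD, THF, 0 °C → rt
Reagents that add atoms: 1-phenyl-1H-tetrazole-5-thiol, Sc1nnnn1-c1ccccc1
Why: Mitsunobu thioetherification, in which the acidic thiol displaces the oxyphosphonium group of the primary C5 alcohol while the tertiary C7 alcohol cannot be activated.

Step 6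
Reactants: 7 (4S,5R)-4-hydroxy-4,6,6-trimethyl-5-{[(1-phenyl-1H-tetrazol-5-yl)sulfanyl]methyl}cyclohex-2-en-1-one
Product: 8 (4S,5R)-4-hydroxy-4,6,6-trimethyl-5-{[(1-phenyl-1H-tetrazol-5-yl)sulfonyl]methyl}cyclohex-2-en-1-one
Conditions: (NH4)6Mo7O24·4H2O (10 mol %), 30% H2O2 (6 equiv), EtOH, 0 °C → rt
Reagents that add atoms: hydrogen peroxide, OO
Why: Molybdate-catalysed peroxide oxidation of a sulfide to the sulfone, to which the electron-poor enone alkene is inert in the absence of base.

Step 7
Reactants: 8 (4S,5R)-4-hydroxy-4,6,6-trimethyl-5-{[(1-phenyl-1H-tetrazol-5-yl)sulfonyl]methyl}cyclohex-2-en-1-one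
Product: 9 (4S,5R)-4,6,6-trimethyl-5-{[(1-phenyl-1H-tetrazol-5-yl)sulfonyl]methyl}-4-(triethylsilyloxy)cyclohex-2-en-1-one
Conditions: Et3SiOTf (1.5 equiv), 2,6-lutidine, CH2Cl2, −78 → 0 °C
Reagents that add atoms: triethylsilyl trifluoromethanesulfonate, CC[Si](CC)(CC)OS(=O)(=O)C(F)(F)F
Why: Silylation of the tertiary alcohol with a silyl triflate, which removes the alkoxide that would otherwise attack the tetrazole ring (Smiles-type transfer) under the base of step 13.

Step 8
Reactants: 10 (S)-citramalic acid
Product: 11 2-[(4S)-2,2,4-trimethyl-5-oxo-1,3-dioxolan-4-yl]acetic acid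
Conditions: Me2C(OMe)2, p-TsOH·H2O (cat.), rt
Reagents that add atoms: 2,2-dimethoxypropane, COC(C)(C)OC
Why: Acid-catalysed acetalisation, in which the α-hydroxy acid unit closes the five-membered dioxolanone in preference to the six-membered alternative, masking the C3 hydroxyl and the C4 carboxyl and leaving the C1 carboxyl free; the quaternary stereocentre is not touched.

Step 9
Reactants: 11 2-[(4S)-2,2,4-trimethyl-5-oxo-1,3-dioxolan-4-yl]acetic acid
Product: 13 (3S)-3-hydroxy-3-methyloxolan-2-one, via hydroxyethyl dioxolanone 12 (not isolated)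
Conditions: BH3·THF, THF, 0 °C → rt; MeOH; then p-TsOH·H2O (cat.), CH2Cl2, rt
Reagents that add atoms: none
Why: Borane reduces the free carboxylic acid chemoselectively beside the dioxolanone, and acid then moves the acyl group to the new primary alcohol (lactonisation) with loss of acetone; C3 takes no part.

Step 10
Reactants: 13 (3S)-3-hydroxy-3-methyloxolan-2-one
Product: 14 (2S)-2,4-dihydroxy-N-methoxy-N,2-dimethylbutanamide
Conditions: MeNH(OMe) (3 equiv), AlMe3 (3 equiv), CH2Cl2, 0 °C → rt; Rochelle salt work-up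
Reagents that add atoms: N,O-dimethylhydroxylamine, CNOC
Why: Aminolysis of the lactone by the dimethylaluminium amide (Weinreb amide formation) opens the ring without affecting C3.

Step 11
Reactants: 14 (2S)-2,4-dihydroxy-N-methoxy-N,2-dimethylbutanamide
Product: 15 (2S)-N-methoxy-N,2-dimethyl-2,4-bis(triethylsilyloxy)butanamide
Conditions: Et3SiOTf (2.5 equiv), 2,6-lutidine, CH2Cl2, −78 → 0 °C
Reagents that add atoms: triethylsilyl trifluoromethanesulfonate, CC[Si](CC)(CC)OS(=O)(=O)C(F)(F)F
Why: Silylation of the primary and the tertiary hydroxyl with the silyl triflate, carried out at once on crude 14 to forestall relactonisation.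

Step 12
Reactants: 15 (2S)-N-methoxy-N,2-dimethyl-2,4-bis(triethylsilyloxy)butanamide
Product: 16 (2S)-2-methyl-2,4-bis(triethylsilyloxy)butanal
Conditions: iBu2AlH (1.3 equiv), THF, −78 °C; Rochelle salt work-up
Reagents that add atoms: none
Why: Hydride reduction of a Weinreb amide stops at the aldehyde through the chelated tetrahedral intermediate, and the quaternary α-carbon cannot epimerise.

Step 13
Reactants: 9 (4S,5R)-4,6,6-trimethyl-5-{[(1-phenyl-1H-tetrazol-5-yl)sulfonyl]methyl}-4-(triethylsilyloxy)cyclohex-2-en-1-one; 16 (2S)-2-methyl-2,4-bis(triethylsilyloxy)butanal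
Product: 17 (4S,5R)-4,6,6-trimethyl-5-[(1E,3S)-3-methyl-3,5-bis(triethylsilyloxy)pent-1-en-1-yl]-4-(triethylsilyloxy)cyclohex-2-en-1-one
Conditions: KN(SiMe3)2 (1.2 equiv) added to 9 + 16 (1.3 equiv), THF, −78 °C → rt
Reagents that add atoms: none
Why: Julia–Kocienski olefination, in which the sulfonyl carbanion adds to the non-enolisable aldehyde and Smiles rearrangement with loss of SO2 and the tetrazololate gives the C4=C5 alkene (E expected, geometry immaterial); the C10 enone needs no protection because neither C11 nor C7 carries hydrogen, and deprotonation in the presence of the aldehyde keeps the carbanion away from the hindered enone.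

Step 14
Reactants: 17 (4S,5R)-4,6,6-trimethyl-5-[(1E,3S)-3-methyl-3,5-bis(triethylsilyloxy)pent-1-en-1-yl]-4-(triethylsilyloxy)cyclohex-2-en-1-one
Product: 19 (3R,4S)-3-[(3R)-3,5-dihydroxy-3-methylpentyl]-4-hydroxy-2,2,4-trimethylcyclohexan-1-one, via saturated tris(triethylsilyl) ether 18 (not isolated)
Conditions: H2 (4 atm), 10% Pd/C, EtOAc–MeOH, rt; filter; then 1 M HCl (aq), MeOH, 0 °C → rt
Reagents that add atoms: none
Why: Heterogeneous catalytic hydrogenation saturates C8=C9 and C4=C5 without reducing the ketone or creating a stereocentre, and dilute acid then cleaves the three silyl ethers.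

Step 15
Reactants: 19 (3R,4S)-3-[(3R)-3,5-dihydroxy-3-methylpentyl]-4-hydroxy-2,2,4-trimethylcyclohexan-1-one; 20 umbelliferone
Product: 21 7-{[(3R)-3-hydroxy-5-[(1R,6S)-6-hydroxy-2,2,6-trimethyl-3-oxocyclohexyl]-3-methylpentyl]oxy}-2H-chromen-2-one (target CNP0414652.1)
Conditions: PPh3, DIAD, THF, 0 °C → rt
Reagents that add atoms: none
Why: Mitsunobu etherification, in which the phenol (pKa about 8) is alkylated by the activated primary C1 alcohol only, since the tertiary C3 and C7 alcohols are not substrates; no stereocentre is involved.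

Compound list
1 | 2-methylfuran | Cc1ccco1 | starting material
2 | 3-methylbut-2-enal | CC(C)=CC=O | starting material
3 | 3-methyl-3-(5-methylfuran-2-yl)butanal | Cc1ccc(o1)C(C)(C)CC=O | intermediate
4 | (5Z)-3,3-dimethyl-4,7-dioxooct-5-enal | O=CCC(C)(C)C(=O)/C=C\C(C)=O | intermediate
5 | (1R,6S)-6-hydroxy-2,2,6-trimethyl-3-oxocyclohex-4-ene-1-carbaldehyde | CC1(C)C(=O)C=C[C@](C)(O)[C@@H]1C=O | intermediate
6 | (4S,5S)-4-hydroxy-5-(hydroxymethyl)-4,6,6-trimethylcyclohex-2-en-1-one | CC1(C)C(=O)C=C[C@](C)(O)[C@@H]1CO | intermediate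
7 | (4S,5R)-4-hydroxy-4,6,6-trimethyl-5-{[(1-phenyl-1H-tetrazol-5-yl)sulfanyl]methyl}cyclohex-2-en-1-one | CC1(C)C(=O)C=C[C@](C)(O)[C@@H]1CSc1nnnn1-c1ccccc1 | intermediate
8 | (4S,5R)-4-hydroxy-4,6,6-trimethyl-5-{[(1-phenyl-1H-tetrazol-5-yl)sulfonyl]methyl}cyclohex-2-en-1-one | CC1(C)C(=O)C=C[C@](C)(O)[C@@H]1CS(=O)(=O)c1nnnn1-c1ccccc1 | intermediate
9 | (4S,5R)-4,6,6-trimethyl-5-{[(1-phenyl-1H-tetrazol-5-yl)sulfonyl]methyl}-4-(triethylsilyloxy)cyclohex-2-en-1-one | CC1(C)C(=O)C=C[C@](C)(O[Si](CC)(CC)CC)[C@@H]1CS(=O)(=O)c1nnnn1-c1ccccc1 | intermediate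
10 | (S)-citramalic acid | C[C@](O)(CC(=O)O)C(=O)O | starting material
11 | 2-[(4S)-2,2,4-trimethyl-5-oxo-1,3-dioxolan-4-yl]acetic acid | C[C@](OC(C)(C)O1)(CC(=O)O)C1=O | intermediate
12 | (5S)-5-(2-hydroxyethyl)-2,2,5-trimethyl-1,3-dioxolan-4-one (not isolated) | C[C@](OC(C)(C)O1)(CCO)C1=O | intermediate
13 | (3S)-3-hydroxy-3-methyloxolan-2-one | C[C@](O)(CCO1)C1=O | intermediate
14 | (2S)-2,4-dihydroxy-N-methoxy-N,2-dimethylbutanamide | C[C@](O)(CCO)C(=O)N(C)OC | intermediate
15 | (2S)-N-methoxy-N,2-dimethyl-2,4-bis(triethylsilyloxy)butanamide | C[C@](O[Si](CC)(CC)CC)(CCO[Si](CC)(CC)CC)C(=O)N(C)OC | intermediate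
16 | (2S)-2-methyl-2,4-bis(triethylsilyloxy)butanal | C[C@](O[Si](CC)(CC)CC)(CCO[Si](CC)(CC)CC)C=O | intermediate
17 | (4S,5R)-4,6,6-trimethyl-5-[(1E,3S)-3-methyl-3,5-bis(triethylsilyloxy)pent-1-en-1-yl]-4-(triethylsilyloxy)cyclohex-2-en-1-one | CC1(C)C(=O)C=C[C@](C)(O[Si](CC)(CC)CC)[C@@H]1/C=C/[C@@](C)(O[Si](CC)(CC)CC)CCO[Si](CC)(CC)CC | intermediate
18 | (3R,4S)-2,2,4-trimethyl-3-[(3R)-3-methyl-3,5-bis(triethylsilyloxy)pentyl]-4-(triethylsilyloxy)cyclohexan-1-one (not isolated) | CC1(C)C(=O)CC[C@](C)(O[Si](CC)(CC)CC)[C@@H]1CC[C@@](C)(O[Si](CC)(CC)CC)CCO[Si](CC)(CC)CC | intermediate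
19 | (3R,4S)-3-[(3R)-3,5-dihydroxy-3-methylpentyl]-4-hydroxy-2,2,4-trimethylcyclohexan-1-one | CC1(C)C(=O)CC[C@](C)(O)[C@@H]1CC[C@@](C)(O)CCO | intermediate
20 | umbelliferone (7-hydroxy-2H-chromen-2-one) | O=c1ccc2ccc(O)cc2o1 | starting material
21 | 7-{[(3R)-3-hydroxy-5-[(1R,6S)-6-hydroxy-2,2,6-trimethyl-3-oxocyclohexyl]-3-methylpentyl]oxy}-2H-chromen-2-one | CC1(C)C(=O)CC[C@](C)(O)[C@@H]1CC[C@@](C)(O)CCOc1ccc2ccc(=O)oc2c1 | target

Total step count: 15. Longest linear sequence: 10 (steps 1–7 and 13–15); the citramalic acid branch is 5 steps (8–12) before the coupling.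

Steps most likely to fail

Step 3 (Proposed new method). The secondary amine may add to the ene-dione and isomerise it from Z to E (which cannot close the ring). The base-type cyclopentenone aldol of the C7 methyl onto C10 or loss of water from the aldol may intervene. The face of the ketone may also be poorly controlled relative to C6; if only the absolute sense were opposite, (S)-proline would be used. Fallback with known chemistry: the amine-sensitive alkene is removed before the aldol and restored afterwards.
- Setting out from 4, Zn dust in AcOH should reduce C8=C9 to give 3,3-dimethyl-4,7-dioxooctanal F1.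
- (R)-Proline in CH2Cl2 then effects the 6-enolexo aldolisation established for saturated keto aldehydes, giving (1R,6S)-6-hydroxy-2,2,6-trimethyl-3-oxocyclohexane-1-carbaldehyde F2.
- NaBH(OAc)3 reduces the aldehyde to (3S,4S)-4-hydroxy-3-(hydroxymethyl)-2,2,4-trimethylcyclohexan-1-one F3.
- Mitsunobu reaction with 1-phenyl-1H-tetrazole-5-thiol gives (3R,4S)-4-hydroxy-2,2,4-trimethyl-3-{[(1-phenyl-1H-tetrazol-5-yl)sulfanyl]methyl}cyclohexan-1-one F4.
- (NH4)6Mo7O24·4H2O with H2O2 gives (3R,4S)-4-hydroxy-2,2,4-trimethyl-3-{[(1-phenyl-1H-tetrazol-5-yl)sulfonyl]methyl}cyclohexan-1-one F5.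
- IBX in DMSO at 70 °C dehydrogenates the ketone at its only α-methylene (C9), and the route is rejoined at 8.

Step 1. The furan may attack the aldehyde carbon instead of the hindered tertiary β-carbon, and the product aldehyde may go on to alkylate a second furan, so that material is lost to bis-furyl condensation. Fallback: the quaternary carbon is built by cuprate addition instead.
- Setting out from 1, Friedel–Crafts acetylation (Ac2O, cat. H3PO4) gives 1-(5-methylfuran-2-yl)ethan-1-one F6.
- Horner–Wadsworth–Emmons reaction with (EtO)2P(O)CH2CO2Et and NaH in THF gives ethyl (2E)-3-(5-methylfuran-2-yl)but-2-enoate F7 (geometry immaterial).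
- Conjugate addition of Me2CuLi with Me3SiCl at −78 → 0 °C gives ethyl 3-methyl-3-(5-methylfuran-2-yl)butanoate F8.
- iBu2AlH in CH2Cl2 at −78 °C reduces the ester to the aldehyde, rejoining the route at 3.

Step 13. The sulfonyl carbanion may add to the enone of a second molecule or decay by self-condensation before it reaches the hindered α-quaternary aldehyde.

Further compounds
F1 | step 3 | 3,3-dimethyl-4,7-dioxooctanal | O=CCC(C)(C)C(=O)CCC(C)=O
F2 | step 3 | (1R,6S)-6-hydroxy-2,2,6-trimethyl-3-oxocyclohexane-1-carbaldehyde | CC1(C)C(=O)CC[C@](C)(O)[C@@H]1C=O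
F3 | step 3 | (3S,4S)-4-hydroxy-3-(hydroxymethyl)-2,2,4-trimethylcyclohexan-1-one | CC1(C)C(=O)CC[C@](C)(O)[C@@H]1CO
F4 | step 3 | (3R,4S)-4-hydroxy-2,2,4-trimethyl-3-{[(1-phenyl-1H-tetrazol-5-yl)sulfanyl]methyl}cyclohexan-1-one | CC1(C)C(=O)CC[C@](C)(O)[C@@H]1CSc1nnnn1-c1ccccc1
F5 | step 3 | (3R,4S)-4-hydroxy-2,2,4-trimethyl-3-{[(1-phenyl-1H-tetrazol-5-yl)sulfonyl]methyl}cyclohexan-1-one | CC1(C)C(=O)CC[C@](C)(O)[C@@H]1CS(=O)(=O)c1nnnn1-c1ccccc1
F6 | step 1 | 1-(5-methylfuran-2-yl)ethan-1-one | CC(=O)c1ccc(C)o1
F7 | step 1 | ethyl (2E)-3-(5-methylfuran-2-yl)but-2-enoate | CCOC(=O)/C=C(\C)c1ccc(C)o1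
F8 | step 1 | ethyl 3-methyl-3-(5-methylfuran-2-yl)butanoate | CCOC(=O)CC(C)(C)c1ccc(C)o1
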